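**Plan**

- Feature: number ring A as O1, C2 (aryl), C3, C4, C5, with C6 the hydroxymethyl carbon on C3 and C7 the aryl carbinol carbon on C4. Once O1–C5 is opened to the tetraol, the chain C2–C3–C4–C7 with its one-carbon branches C6 and C5 has a twofold axis (C2 and C7 both S, C3 and C4 both R).
- Retrosynthesis: remove the two phenol silyl groups; return the C6/C7 diol to a γ-lactone (C6 acyl–O–C7) and the C5 methylene to a lactone carbonyl, giving a C2-symmetric cis-fused bislactone; open both lactone C–O bonds to a bis-imide diol; cut C2–C3 and C7–C4 as aldol bonds to a succinyl bis-oxazolidinone and two molecules of O-silyl vanillin.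
- Forward: the three fragments are joined in one double aldol step (no ring); both five-membered lactones then close with loss of the auxiliaries; one lactone is reduced through its lactol to the cyclic ether (ring A); the other is opened reductively to the C6/C7 diol; the phenols are freed.
- Stereochemistry: all four stereocentres arise in the double aldol step, each half controlled by its own (S)-4-benzyl auxiliary through a Z-boron enolate. The 3,4-cis relation of ring A is the threo succinate core, held in the cis-fused bicycle until the lactones are gone.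

Key step: step 3

Remark: the phenols are carried as triisopropylsilyl ethers instead of benzyl ethers, so that the last deprotection uses fluoride and cannot hydrogenolyse the electron-rich benzylic C–O bonds at C2 and C7.
Notation: Ar = 3-methoxy-4-(triisopropylsilyloxy)phenyl; C2–C7 are the target positions defined above, used also for the intermediates.

**Route**

Step 1
Reactants: 1 vanillin
Product: 2 3-methoxy-4-(triisopropylsilyloxy)benzaldehyde
Conditions: iPr3SiCl (1.1 equiv), imidazole (2.2 equiv), DMF, 0 °C to rt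
Reagents that add atoms: triisopropylsilyl chloride, CC(C)[Si](Cl)(C(C)C)C(C)C
Why: Imidazole-promoted O-silylation of the phenol (silyl ether formation); the hindered aryl silyl ether should survive the boron aldol, the hydride steps and BF3 at low temperature, and leave at the end with fluoride.

Step 2
Reactants: 3 (S)-4-benzyl-2-oxazolidinone (2 equiv); 4 succinyl chloride (1 equiv)
Product: 6 1,4-bis[(S)-4-benzyl-2-oxooxazolidin-3-yl]butane-1,4-dione, via lithium oxazolidinide 5 (not isolated)
Conditions: nBuLi (2.0 equiv), THF, −78 °C; then 4, −78 to 0 °C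
Reagents that add atoms: none
Why: N-acylation of the lithiated oxazolidinone by an acid chloride, carried out at both ends of the diacid chloride (the standard entry to N-acyl oxazolidinones); no stereocentre is formed and the auxiliary centres are not touched.

Step 3
Reactants: 6 1,4-bis[(S)-4-benzyl-2-oxooxazolidin-3-yl]butane-1,4-dione; 2 3-methoxy-4-(triisopropylsilyloxy)benzaldehyde (2.5 equiv)
Product: 9 (2S,3S)-1,4-bis[(S)-4-benzyl-2-oxooxazolidin-3-yl]-2,3-bis[(S)-hydroxy(Ar)methyl]butane-1,4-dione, via bis(dibutylboron) enolate 7 (not isolated), via bis(dibutylboron) aldolate 8 (not isolated)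
Conditions: nBu2BOTf (2.4 equiv), iPr2NEt (2.8 equiv), CH2Cl2, −78 to 0 °C; then 2, −78 to 0 °C; pH 7 buffer (NaH2PO4/Na2HPO4), MeOH, 30% H2O2, 0 °C
Reagents that add atoms: none
Why: Complexation of each imide carbonyl by nBu2BOTf and deprotonation by iPr2NEt gives the (Z,Z)-bis(boron enolate) 7; each enolate in turn binds one molecule of 2 at boron and adds through a closed six-membered chair transition state, forming C2–C3 and C7–C4 and leaving the bis-aldolate 8, which the buffered peroxide work-up cleaves to 9. The closest known reaction is the Evans boron syn-aldol addition of N-acyl oxazolidinones, which is also used on N-succinyl imides; here it runs at both ends of one succinyl unit. No ring closes in this step: the carbonyl that each new aldolate oxygen could reach is masked as an enolate until it has itself reacted, and boron aldolates are too weakly nucleophilic to lactonise at or below 0 °C. C3 and C4 are set by enolate-face selection, the benzyl group of each (S)-auxiliary blocking one face of its own enolate in the dipole-opposed conformation; C2 and C7 are set by the Z enolate geometry and the equatorial aryl group in the chair, which makes each half syn. The step needs syn over anti and the same absolute sense at both ends, that is the C2-symmetric adduct and not the meso one; two identical auxiliaries acting under reagent control secure this, the second addition being expected to follow its own auxiliary despite the stereocentres already present next to it.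

Step 4
Reactants: 9 (2S,3S)-1,4-bis[(S)-4-benzyl-2-oxooxazolidin-3-yl]-2,3-bis[(S)-hydroxy(Ar)methyl]butane-1,4-dione
Product: 11 (1S,4S,5S,8S)-4,8-di-Ar-3,7-dioxabicyclo[3.3.0]octane-2,6-dione, via monolactone imide 10 (not isolated)
Conditions: Et3N (2 equiv), DMAP (0.1 equiv), CH2Cl2, rt
Reagents that add atoms: none
Why: Two consecutive 5-exo-trig transacylations (lactonisation with expulsion of the oxazolidinone), the C2 hydroxyl onto C5 and the C7 hydroxyl onto C6; the threo C3–C4 core places the second hydroxyl and imide cis on the first lactone, so only the cis-fused bicycle with both aryl groups on its convex face can form and no stereocentre is touched, and a weak amine base is chosen because stronger bases invite retro-aldol cleavage and β-elimination of the β-acyloxy lactone.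

Step 5
Reactants: 11 (1S,4S,5S,8S)-4,8-di-Ar-3,7-dioxabicyclo[3.3.0]octane-2,6-dione
Product: 12 (1S,4S,5S,8S)-4,8-di-Ar-6-hydroxy-3,7-dioxabicyclo[3.3.0]octan-2-one (both anomers at the hemiacetal carbon)
Conditions: iBu2AlH (1.05 equiv), CH2Cl2, −78 °C; aq. KNaC4H4O6 (potassium sodium tartrate)
Reagents that add atoms: none
Why: Partial reduction of a lactone to its lactol with iBu2AlH, which stops at the hemiacetal stage at −78 °C; the two carbonyls are homotopic, so attack at either gives the same lactol, one equivalent of hydride is used so that the second lactone is largely spared, and recovered 11 is returned to the step.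

Step 6
Reactants: 12 (1S,4S,5S,8S)-4,8-di-Ar-6-hydroxy-3,7-dioxabicyclo[3.3.0]octan-2-one
Product: 13 (1S,4S,5R,8S)-4,8-di-Ar-3,7-dioxabicyclo[3.3.0]octan-2-one
Conditions: Et3SiH (4 equiv), BF3·OEt2 (1.5 equiv), CH2Cl2, −78 °C; aq. NaHCO3
Reagents that add atoms: none
Why: Ionic hydrogenation of a lactol (BF3-assisted loss of the anomeric hydroxyl and hydride transfer from Et3SiH to C5) gives the C5 methylene of ring A, which is not a stereocentre; at −78 °C the hemiacetal should ionise well before the benzylic C2–O and C7–O bonds, so C2, C3, C4 and C7 are untouched.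

Step 7
Reactants: 13 (1S,4S,5R,8S)-4,8-di-Ar-3,7-dioxabicyclo[3.3.0]octan-2-one
Product: 14 (2S,3R,4R)-2-Ar-4-[(S)-hydroxy(Ar)methyl]-3-(hydroxymethyl)tetrahydrofuran
Conditions: LiBH4 (3 equiv), THF, 0 °C to rt; aq. NH4Cl
Reagents that add atoms: none
Why: Hydride reduction of the remaining γ-lactone to its 1,4-diol turns C6 into the hydroxymethyl group and frees the C7 carbinol without breaking any bond at a stereocentre; LiBH4 is chosen because it leaves aryl silyl ethers alone.

Step 8
Reactants: 14 (2S,3R,4R)-2-Ar-4-[(S)-hydroxy(Ar)methyl]-3-(hydroxymethyl)tetrahydrofuran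
Product: 15 target
Conditions: Bu4NF (2.4 equiv), AcOH (2.4 equiv), THF, 0 °C
Reagents that add atoms: none
Why: Fluoride cleavage of the two aryl silyl ethers (desilylation); the buffered, non-acidic, non-reductive medium should prevent both acid-induced closure of the C6 hydroxyl onto C7 and cleavage of the benzylic C–O bonds, so all four stereocentres are delivered unchanged.

**Compound list**

1 | vanillin (4-hydroxy-3-methoxybenzaldehyde) | COc1cc(C=O)ccc1O | starting material
2 | 3-methoxy-4-(triisopropylsilyloxy)benzaldehyde | COc1cc(C=O)ccc1O[Si](C(C)C)(C(C)C)C(C)C | intermediate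
3 | (S)-4-benzyl-2-oxazolidinone | O=C1N[C@@H](Cc2ccccc2)CO1 | starting material
4 | succinyl chloride (butanedioyl dichloride) | O=C(Cl)CCC(=O)Cl | starting material
5 | N-lithio-(S)-4-benzyl-2-oxazolidinone | [Li]N1[C@@H](Cc2ccccc2)COC1=O | intermediate
6 | 1,4-bis[(S)-4-benzyl-2-oxooxazolidin-3-yl]butane-1,4-dione | O=C(CCC(=O)N1[C@@H](Cc2ccccc2)COC1=O)N1[C@@H](Cc2ccccc2)COC1=O | intermediate
7 | (1Z,3Z)-1,4-bis[(S)-4-benzyl-2-oxooxazolidin-3-yl]-1,4-bis(dibutylboryloxy)buta-1,3-diene | CCCCB(CCCC)O/C(=C\C=C(/OB(CCCC)CCCC)N1[C@@H](Cc2ccccc2)COC1=O)N1[C@@H](Cc2ccccc2)COC1=O | intermediate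
8 | bis(O-dibutylboryl) aldolate of 9 | COc1cc([C@@H](OB(CCCC)CCCC)[C@@H](C(=O)N2[C@@H](Cc3ccccc3)COC2=O)[C@H](C(=O)N2[C@@H](Cc3ccccc3)COC2=O)[C@H](OB(CCCC)CCCC)c2ccc(O[Si](C(C)C)(C(C)C)C(C)C)c(OC)c2)ccc1O[Si](C(C)C)(C(C)C)C(C)C | intermediate
9 | (2S,3S)-1,4-bis[(S)-4-benzyl-2-oxooxazolidin-3-yl]-2,3-bis[(S)-hydroxy(3-methoxy-4-triisopropylsilyloxyphenyl)methyl]butane-1,4-dione | COc1cc([C@@H](O)[C@@H](C(=O)N2[C@@H](Cc3ccccc3)COC2=O)[C@H](C(=O)N2[C@@H](Cc3ccccc3)COC2=O)[C@H](O)c2ccc(O[Si](C(C)C)(C(C)C)C(C)C)c(OC)c2)ccc1O[Si](C(C)C)(C(C)C)C(C)C | intermediate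
10 | (S)-4-benzyl-3-{(2S,3S,4S)-2-Ar-4-[(S)-hydroxy(Ar)methyl]-5-oxotetrahydrofuran-3-carbonyl}oxazolidin-2-one | COc1cc([C@@H](O3)[C@@H](C(=O)N2[C@@H](Cc4ccccc4)COC2=O)[C@H](C3=O)[C@H](O)c2ccc(O[Si](C(C)C)(C(C)C)C(C)C)c(OC)c2)ccc1O[Si](C(C)C)(C(C)C)C(C)C | intermediate
11 | (1S,4S,5S,8S)-4,8-bis(3-methoxy-4-triisopropylsilyloxyphenyl)-3,7-dioxabicyclo[3.3.0]octane-2,6-dione (cis-fused, both aryl groups on the convex face) | COc1cc([C@@H](O3)[C@@H](C4=O)[C@H](C3=O)[C@H](O4)c2ccc(O[Si](C(C)C)(C(C)C)C(C)C)c(OC)c2)ccc1O[Si](C(C)C)(C(C)C)C(C)C | intermediate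
12 | (1S,4S,5S,8S)-6-hydroxy-4,8-bis(3-methoxy-4-triisopropylsilyloxyphenyl)-3,7-dioxabicyclo[3.3.0]octan-2-one (anomeric mixture at C6 of the bicycle) | COc1cc([C@@H](O3)[C@@H](C4=O)[C@H](C3O)[C@H](O4)c2ccc(O[Si](C(C)C)(C(C)C)C(C)C)c(OC)c2)ccc1O[Si](C(C)C)(C(C)C)C(C)C | intermediate
13 | (1S,4S,5R,8S)-4,8-bis(3-methoxy-4-triisopropylsilyloxyphenyl)-3,7-dioxabicyclo[3.3.0]octan-2-one | COc1cc([C@@H](O3)[C@@H](C4=O)[C@H](C3)[C@H](O4)c2ccc(O[Si](C(C)C)(C(C)C)C(C)C)c(OC)c2)ccc1O[Si](C(C)C)(C(C)C)C(C)C | intermediate
14 | (2S,3R,4R)-4-[(S)-hydroxy(3-methoxy-4-triisopropylsilyloxyphenyl)methyl]-3-(hydroxymethyl)-2-(3-methoxy-4-triisopropylsilyloxyphenyl)tetrahydrofuran | COc1cc([C@@H](O)[C@H]2CO[C@H](c3ccc(O[Si](C(C)C)(C(C)C)C(C)C)c(OC)c3)[C@H]2CO)ccc1O[Si](C(C)C)(C(C)C)C(C)C | intermediate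
15 | (2S,3R,4R)-2-(4-hydroxy-3-methoxyphenyl)-4-[(S)-hydroxy(4-hydroxy-3-methoxyphenyl)methyl]-3-(hydroxymethyl)tetrahydrofuran | COc1cc([C@@H](O)[C@H]2CO[C@H](c3ccc(O)c(OC)c3)[C@H]2CO)ccc1O | target

**Step count and risks**

Total step count: 8. Longest linear sequence: 7 steps (step 2, or step 1, followed by steps 3 to 8).

Steps most likely to fail:

Step 3. What may go wrong: incomplete enolisation of the second imide, lactonisation of a first aldolate onto the neighbouring imide before the second addition, and loss of facial control in the second, more hindered addition. Fallback: run the two aldol additions as separate operations with the first carbinol masked. Setting out from 6, enolisation with one equivalent of nBu2BOTf/iPr2NEt and addition of one equivalent of 2 should give the mono-aldol adduct F1. Silylation (Et3SiOTf, 2,6-lutidine, CH2Cl2, −78 °C) gives its triethylsilyl ether F2, in which lactonisation is blocked. A second boron aldol addition of 2 at the remaining methylene gives the mono-silylated bis-aldol adduct F3. HF·pyridine in THF/pyridine at 0 °C removes the alkyl triethylsilyl group ahead of the aryl triisopropylsilyl ethers, and the route is rejoined at 9.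

Step 5. What may go wrong: over-reduction at the second, equally reactive lactone (a statistical limit on mono-reduction) and reductive ring-opening. Fallback: replace the statistical differentiation by one built in during a stepwise aldol sequence. Setting out from 6 and passing through F1, F2 and F3 as described for step 3, lactonisation of F3 (Et3N, DMAP, CH2Cl2) can involve only the free carbinol and should give the lactone imide F4 (lactone C6–O–C7, imide at C5, silyl ether at the C2 oxygen). LiBH4/MeOH in THF at 0 °C reduces the imide to the primary alcohol F5. HF·pyridine frees the C2 hydroxyl to give the diol lactone F6. Mitsunobu cyclodehydration (PPh3, DIAD, THF, 0 °C), in which the primary C5 hydroxyl is activated and displaced by the C2 oxygen with retention at C2, closes ring A and rejoins the route at 13, so steps 5 and 6 are both bypassed.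

Step 4. What may go wrong: base-induced retro-aldol cleavage, β-elimination across C2–C3 or C7–C4 once a lactone has formed, or attack of a carbinol oxygen on the ring carbonyl of its own auxiliary in place of lactonisation. Fallback: separate auxiliary removal from ring closure. Setting out from 9, LiOH/H2O2 in THF/H2O at 0 °C cleaves both imides to give the dihydroxy diacid F7. Carbodiimide dehydration (EDC·HCl, DMAP cat., CH2Cl2, 0 °C) of its two γ-hydroxy acid units closes both lactones and returns the route at 11.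

Further compounds
F1 | step 3 | (S)-2-[(S)-hydroxy(Ar)methyl]-1,4-bis[(S)-4-benzyl-2-oxooxazolidin-3-yl]butane-1,4-dione | COc1cc([C@@H](O)[C@@H](C(=O)N2[C@@H](Cc3ccccc3)COC2=O)CC(=O)N2[C@@H](Cc3ccccc3)COC2=O)ccc1O[Si](C(C)C)(C(C)C)C(C)C
F2 | step 3 | triethylsilyl ether of F1 | COc1cc([C@@H](O[Si](CC)(CC)CC)[C@@H](C(=O)N2[C@@H](Cc3ccccc3)COC2=O)CC(=O)N2[C@@H](Cc3ccccc3)COC2=O)ccc1O[Si](C(C)C)(C(C)C)C(C)C
F3 | step 3 | mono-triethylsilyl ether of 9 | COc1cc([C@@H](O[Si](CC)(CC)CC)[C@@H](C(=O)N2[C@@H](Cc3ccccc3)COC2=O)[C@H](C(=O)N2[C@@H](Cc3ccccc3)COC2=O)[C@H](O)c2ccc(O[Si](C(C)C)(C(C)C)C(C)C)c(OC)c2)ccc1O[Si](C(C)C)(C(C)C)C(C)C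
F4 | step 5 | (S)-4-benzyl-3-{(2S,3S,4S)-2-Ar-5-oxo-4-[(S)-(triethylsilyloxy)(Ar)methyl]tetrahydrofuran-3-carbonyl}oxazolidin-2-one | COc1cc([C@@H](O[Si](CC)(CC)CC)[C@@H](C4=O)[C@H](C(=O)N2[C@@H](Cc3ccccc3)COC2=O)[C@H](O4)c2ccc(O[Si](C(C)C)(C(C)C)C(C)C)c(OC)c2)ccc1O[Si](C(C)C)(C(C)C)C(C)C
F5 | step 5 | (3S,4R,5S)-5-Ar-4-(hydroxymethyl)-3-[(S)-(triethylsilyloxy)(Ar)methyl]dihydrofuran-2(3H)-one | COc1cc([C@@H](O[Si](CC)(CC)CC)[C@@H](C4=O)[C@H](CO)[C@H](O4)c2ccc(O[Si](C(C)C)(C(C)C)C(C)C)c(OC)c2)ccc1O[Si](C(C)C)(C(C)C)C(C)C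
F6 | step 5 | (3S,4R,5S)-5-Ar-3-[(S)-hydroxy(Ar)methyl]-4-(hydroxymethyl)dihydrofuran-2(3H)-one | COc1cc([C@@H](O)[C@@H](C4=O)[C@H](CO)[C@H](O4)c2ccc(O[Si](C(C)C)(C(C)C)C(C)C)c(OC)c2)ccc1O[Si](C(C)C)(C(C)C)C(C)C
F7 | step 4 | (2S,3S)-2,3-bis[(S)-hydroxy(Ar)methyl]butanedioic acid | COc1cc([C@@H](O)[C@@H](C(=O)O)[C@H](C(=O)O)[C@H](O)c2ccc(O[Si](C(C)C)(C(C)C)C(C)C)c(OC)c2)ccc1O[Si](C(C)C)(C(C)C)C(C)C
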